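**Retrosynthetic overview**

- Ring B is numbered C1 (CH2 bridge), C2 (OH), C3 (butyryl), C4 (OMe), C5 (H), C6 (OH). The strategy rests on C1 lying between the oxygenated carbons C2 and C6 and para to C4–OMe: C2–C5 map onto a 3-methoxycyclobutenone (C2 = its carbonyl carbon) and C6, C1 onto a 1-silyloxyalkyne that already carries the bridge carbon.
- Last disconnection: the ring A carbon–CH2 bond, made by conjugate addition of butyrylfilicinic acid to the ortho-quinone methide released from a benzylic methyl ether on ring B.
- Before that: the ring B C3–butyryl bond, made by ortho-lithiation and Weinreb acylation ahead of the union, so that no Lewis acid meets the benzylic ether or the bridged product. The benzylic oxygen is carried as a methyl ether, so that acidic methanolysis is degenerate at that carbon.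
- Key disconnection: ring B C1–C2 and C5–C6 by benzannulation of the cyclobutenone with the silyloxyalkyne. Ring B is the only ring formed (step 3); ring A is bought as phloroglucinol and dearomatised by geminal C-methylation.

Key step: step 3

Remark: the target has no stereocentre and is drawn as one enol tautomer of ring A; the tautomers interconvert freely and are treated as one compound.

**Route**

Step 1
Reactants: 1 methyl methoxyacetate
Product: 3 triisopropyl[(3-methoxyprop-1-yn-1-yl)oxy]silane, via lithium 3-methoxyprop-1-yn-1-olate 2 (not isolated)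
Conditions: CH2Br2, LiTMP (lithium 2,2,6,6-tetramethylpiperidide), THF, −78 °C (gives LiCHBr2); add 1; LiN(SiMe3)2; n-BuLi, −78 to 0 °C; iPr3SiOTf (2.1 equiv), −78 °C; distillation
Reagents that add atoms: dibromomethane, BrCBr; triisopropylsilyl trifluoromethanesulfonate, CC(C)[Si](OS(=O)(=O)C(F)(F)F)(C(C)C)C(C)C
Why: The ynolate stage of the Kowalski ester homologation (addition of LiCHBr2, enolate formation, bromine–lithium exchange and 1,2-shift of the methoxymethyl group) should give ynolate 2, which the bulky silyl triflate traps on oxygen as the silyl ynol ether.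

Step 2
Reactants: 4 3-ethoxycyclobut-2-en-1-one
Product: 5 3-methoxycyclobut-2-en-1-one
Conditions: MeOH (anhydrous, large excess), camphorsulfonic acid (cat.), rt; NaHCO3; evaporate; repeat once
Reagents that add atoms: methanol, CO
Why: Acid-catalysed alkoxy exchange of a vinylogous ester (addition of methanol at C3 of the protonated enone, loss of ethanol) should be driven to the methyl ether by the excess of methanol, at a temperature too low for ring opening.

Step 3
Reactants: 5 3-methoxycyclobut-2-en-1-one; 3 triisopropyl[(3-methoxyprop-1-yn-1-yl)oxy]silane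
Product: 10 5-methoxy-2-(methoxymethyl)-3-[(triisopropylsilyl)oxy]phenol, via vinylketene 6 (not isolated), via cyclobutenone adduct 7 (not isolated), via dienylketene 8 (not isolated), via cyclohexadienone 9 (not isolated)
Conditions: 3 (1.2 equiv), PhMe, 80 °C, slow addition of 5; then 100 °C; base-washed glassware; chromatography on Et3N-deactivated SiO2
Reagents that add atoms: none
Why: Four-electron conrotatory opening of the strained ring of 5 gives vinylketene 6, whose ketene C=C adds to the silyloxyalkyne in a [2+2] cycloaddition to cyclobutenone 7; 7 opens again to dienylketene 8, which closes to dienone 9 and tautomerises to phenol 10. The closest known reaction type is the Danheiser benzannulation of cyclobutenones with trialkylsilyloxyalkynes to monosilylated resorcinols, of which the thermal union of a 3-alkoxycyclobutenone with an alkoxyalkyne to a 3,5-dialkoxyphenol is the nearest case. Ring B closes by thermal six-electron disrotatory electrocyclisation of 8, in which the ketene carbon (C2) rejoins the terminal methylene carbon (C3) after the cycloaddition has made the two new bonds C1–C2 and C5–C6. No stereocentre remains in 10, since the single one of 7 is destroyed in the second ring opening. The step needs regiocontrol in the cycloaddition, and the polarised silyloxyalkyne secures it: its carbon remote from oxygen is the nucleophilic one and bonds to the ketene carbonyl carbon, so that the methoxymethyl carbon comes to lie between the two oxygenated carbons and para to OMe. It also needs the ketene to be captured by the alkyne faster than by itself or by the product phenol, which the electron-rich alkyne in slight excess and the slow addition of 5 should secure.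

Step 4
Reactants: 10 5-methoxy-2-(methoxymethyl)-3-[(triisopropylsilyl)oxy]phenol
Product: 11 triisopropyl[5-methoxy-3-(methoxymethoxy)-2-(methoxymethyl)phenoxy]silane
Conditions: MOMCl, iPr2NEt, CH2Cl2, 0 °C to rt
Reagents that add atoms: chloromethyl methyl ether, COCCl
Why: Base-mediated O-alkylation of the free phenol (Williamson type) installs an acetal that will direct lithiation, under non-acidic conditions that should leave the ionisable benzylic ether and the silyl ether untouched.

Step 5
Reactants: 11 triisopropyl[5-methoxy-3-(methoxymethoxy)-2-(methoxymethyl)phenoxy]silane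
Product: 13 1-{6-methoxy-2-(methoxymethoxy)-3-(methoxymethyl)-4-[(triisopropylsilyl)oxy]phenyl}butan-1-one, via aryllithium 12 (not isolated)
Conditions: n-BuLi, THF, −20 to 0 °C; N-methoxy-N-methylbutanamide, −78 to 0 °C; H2O
Reagents that add atoms: N-methoxy-N-methylbutanamide, CCCC(=O)N(C)OC
Why: Directed ortho-metalation at the ring C–H flanked by OMOM and OMe followed by Weinreb ketone synthesis should place the butyryl group on C3 of ring B without any Lewis acid, and lithiation at the other open position would lead to the same compound 15 after both deprotections.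

Step 6
Reactants: 13 1-{6-methoxy-2-(methoxymethoxy)-3-(methoxymethyl)-4-[(triisopropylsilyl)oxy]phenyl}butan-1-one
Product: 14 1-{2-hydroxy-6-methoxy-3-(methoxymethyl)-4-[(triisopropylsilyl)oxy]phenyl}butan-1-one
Conditions: HCl (cat.), MeOH, rt
Reagents that add atoms: none
Why: Acid-catalysed transacetalisation to methanol should remove the MOM group beside the ketone, any methanolysis at the benzylic methyl ether being degenerate in this solvent and any early loss of the silyl group only anticipating step 7.

Step 7
Reactants: 14 1-{2-hydroxy-6-methoxy-3-(methoxymethyl)-4-[(triisopropylsilyl)oxy]phenyl}butan-1-one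
Product: 15 1-[2,4-dihydroxy-6-methoxy-3-(methoxymethyl)phenyl]butan-1-one
Conditions: Bu4NF, AcOH, THF, 0 °C
Reagents that add atoms: none
Why: Fluoride-mediated desilylation of the aryl silyl ether, buffered with acetic acid so that no free phenoxide expels methoxide early, should free the hydroxyl para to the ketone.

Step 8
Reactants: 16 phloroglucinol; 17 butyryl chloride
Product: 18 1-(2,4,6-trihydroxyphenyl)butan-1-one
Conditions: AlCl3, PhNO2–CH2Cl2, 0 to 50 °C; aq. HCl
Reagents that add atoms: none
Why: Friedel–Crafts C-acylation of phloroglucinol should stop at the monoketone because the first acyl group deactivates the ring.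

Step 9
Reactants: 18 1-(2,4,6-trihydroxyphenyl)butan-1-one
Product: 19 2-butanoyl-3,5-dihydroxy-4,4-dimethylcyclohexa-2,5-dien-1-one (butyrylfilicinic acid)
Conditions: NaOMe (excess), MeI (2.2 equiv), MeOH, 0 °C to rt; aq. HCl
Reagents that add atoms: iodomethane, CI
Why: Dearomatising double C-methylation of the acylphloroglucinol anion at one ring carbon is the standard entry to acylfilicinic acids, and limiting the methyl iodide should hold back the tri- and tetramethylated products.

Step 10
Reactants: 15 1-[2,4-dihydroxy-6-methoxy-3-(methoxymethyl)phenyl]butan-1-one; 19 2-butanoyl-3,5-dihydroxy-4,4-dimethylcyclohexa-2,5-dien-1-one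
Product: 21 2-butanoyl-6-[(3-butanoyl-2,6-dihydroxy-4-methoxyphenyl)methyl]-3,5-dihydroxy-4,4-dimethylcyclohexa-2,5-dien-1-one, via ortho-quinone methide 20 (not isolated)
Conditions: 19 (2 equiv), PhMe, 105 °C, argon sweep to carry off MeOH
Reagents that add atoms: none
Why: Thermal 1,4-elimination of methanol from the ortho-hydroxybenzyl methyl ether, assisted by the acidic trione, should give ortho-quinone methide 20, and Michael addition of the one enolic C–H carbon of 19 followed by rearomatisation of ring B forms the methylene bridge.

**Compound list**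

1 | methyl methoxyacetate | COCC(=O)OC | starting material
2 | lithium 3-methoxyprop-1-yn-1-olate | [Li+].[O-]C#CCOC | intermediate
3 | triisopropyl[(3-methoxyprop-1-yn-1-yl)oxy]silane | COCC#CO[Si](C(C)C)(C(C)C)C(C)C | intermediate
4 | 3-ethoxycyclobut-2-en-1-one | CCOC1=CC(=O)C1 | starting material
5 | 3-methoxycyclobut-2-en-1-one | COC1=CC(=O)C1 | intermediate
6 | 3-methoxybuta-1,3-dien-1-one (vinylketene) | COC(=C)C=C=O | intermediate
7 | 4-(1-methoxyethenyl)-2-(methoxymethyl)-3-[(triisopropylsilyl)oxy]cyclobut-2-en-1-one (racemic) | COCC1=C(O[Si](C(C)C)(C(C)C)C(C)C)C(C(=C)OC)C1=O | intermediate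
8 | (3E)-5-methoxy-2-(methoxymethyl)-3-[(triisopropylsilyl)oxy]hexa-1,3,5-trien-1-one (ketene carbon and methoxyvinyl group cis) | COCC(=C=O)/C(O[Si](C(C)C)(C(C)C)C(C)C)=C\C(OC)=C | intermediate
9 | 5-methoxy-2-(methoxymethyl)-3-[(triisopropylsilyl)oxy]cyclohexa-2,4-dien-1-one | COCC1=C(O[Si](C(C)C)(C(C)C)C(C)C)C=C(OC)CC1=O | intermediate
10 | 5-methoxy-2-(methoxymethyl)-3-[(triisopropylsilyl)oxy]phenol | COCc1c(O)cc(OC)cc1O[Si](C(C)C)(C(C)C)C(C)C | intermediate
11 | triisopropyl[5-methoxy-3-(methoxymethoxy)-2-(methoxymethyl)phenoxy]silane | COCOc1cc(OC)cc(O[Si](C(C)C)(C(C)C)C(C)C)c1COC | intermediate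
12 | {2-methoxy-6-(methoxymethoxy)-5-(methoxymethyl)-4-[(triisopropylsilyl)oxy]phenyl}lithium | COCOc1c([Li])c(OC)cc(O[Si](C(C)C)(C(C)C)C(C)C)c1COC | intermediate
13 | 1-{6-methoxy-2-(methoxymethoxy)-3-(methoxymethyl)-4-[(triisopropylsilyl)oxy]phenyl}butan-1-one | CCCC(=O)c1c(OC)cc(O[Si](C(C)C)(C(C)C)C(C)C)c(COC)c1OCOC | intermediate
14 | 1-{2-hydroxy-6-methoxy-3-(methoxymethyl)-4-[(triisopropylsilyl)oxy]phenyl}butan-1-one | CCCC(=O)c1c(OC)cc(O[Si](C(C)C)(C(C)C)C(C)C)c(COC)c1O | intermediate
15 | 1-[2,4-dihydroxy-6-methoxy-3-(methoxymethyl)phenyl]butan-1-one | CCCC(=O)c1c(OC)cc(O)c(COC)c1O | intermediate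
16 | phloroglucinol | Oc1cc(O)cc(O)c1 | starting material
17 | butyryl chloride | CCCC(=O)Cl | starting material
18 | 1-(2,4,6-trihydroxyphenyl)butan-1-one | CCCC(=O)c1c(O)cc(O)cc1O | intermediate
19 | 2-butanoyl-3,5-dihydroxy-4,4-dimethylcyclohexa-2,5-dien-1-one | CCCC(=O)C1=C(O)C(C)(C)C(O)=CC1=O | intermediate
20 | 4-butanoyl-5-hydroxy-3-methoxy-6-methylidenecyclohexa-2,4-dien-1-one | CCCC(=O)C1=C(O)C(=C)C(=O)C=C1OC | intermediate
21 | 2-butanoyl-6-[(3-butanoyl-2,6-dihydroxy-4-methoxyphenyl)methyl]-3,5-dihydroxy-4,4-dimethylcyclohexa-2,5-dien-1-one | CCCC(=O)C1=C(O)C(C)(C)C(O)=C(Cc2c(O)cc(OC)c(C(=O)CCC)c2O)C1=O | target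

**Step count**

Total: 10 steps. Longest linear sequence: 7 steps (steps 1, 3, 4, 5, 6, 7, 10).

**Steps most likely to fail**

Step 3. The electrocyclic opening of the vinylogous ester 5 may be slow, so that the temperature needed lets the ketene dimerise or acylate the product phenol, and lets the ortho-hydroxybenzyl ether of 10 begin to lose methanol. The fallback generates the same ketene at room temperature by photochemical Wolff rearrangement; it sets out from silyloxyalkyne 3 and comes back to the route at phenol 10. Purchased 3,3-dimethoxybutan-2-one (CC(=O)C(C)(OC)OC) would be heated with a trace of TsOH while methanol distils, to give 3-methoxybut-3-en-2-one F1. Its lithium enolate (LiN(SiMe3)2, THF, −78 °C) would be acylated with 2,2,2-trifluoroethyl trifluoroacetate to 1,1,1-trifluoro-5-methoxyhex-5-ene-2,4-dione F2. Detrifluoroacetylative diazo transfer (MsN3, Et3N, H2O, MeCN) would then give 1-diazo-3-methoxybut-3-en-2-one F3. Irradiation of F3 with 3 (Pyrex, near 300 nm, ClCH2CH2Cl, rt) should expel nitrogen and give ketene 6, which enters the same sequence through 7, 8 and 9 on brief warming to 80 °C and ends at 10.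

Step 10. Loss of methanol may be too slow at a temperature the product tolerates. Prolonged heating may exchange the two halves of the methylene bridge by retro-Michael reaction, and 15 may alkylate itself at its open ring position. The fallback ionises the ether with acid at low temperature one step earlier, while the silyl group still shields that position; it sets out from 14 and comes back at target 21. Treating 14 with 19 and TsOH·H2O (10 mol %) in CH2Cl2 at 0 °C to rt should give, by Friedel–Crafts-type alkylation of the enol, 2-butanoyl-6-({3-butanoyl-2-hydroxy-4-methoxy-6-[(triisopropylsilyl)oxy]phenyl}methyl)-3,5-dihydroxy-4,4-dimethylcyclohexa-2,5-dien-1-one F5. Buffered desilylation (Bu4NF, AcOH, THF, 0 °C) would then give 21.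

Step 5. Metalation may be incomplete or may go to the benzylic methylene beside the OMOM group instead of the ring. The fallback replaces deprotonation by halogen–metal exchange; it sets out from 11 and comes back at aryllithium 12 and so at 13. NBS (MeCN, −20 °C) should brominate the electron-rich ring at the open position not shielded by the silyl ether, giving [4-bromo-5-methoxy-3-(methoxymethoxy)-2-(methoxymethyl)phenoxy]triisopropylsilane F4. n-BuLi at −78 °C would convert F4 into 12 within minutes, and 12 is acylated as in step 5.

**Further compounds**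

F1 | step 3 | 3-methoxybut-3-en-2-one | CC(=O)C(=C)OC
F2 | step 3 | 1,1,1-trifluoro-5-methoxyhex-5-ene-2,4-dione | COC(=C)C(=O)CC(=O)C(F)(F)F
F3 | step 3 | 1-diazo-3-methoxybut-3-en-2-one | COC(=C)C(=O)C=[N+]=[N-]
F4 | step 5 | [4-bromo-5-methoxy-3-(methoxymethoxy)-2-(methoxymethyl)phenoxy]triisopropylsilane | COCOc1c(Br)c(OC)cc(O[Si](C(C)C)(C(C)C)C(C)C)c1COC
F5 | step 10 | 2-butanoyl-6-({3-butanoyl-2-hydroxy-4-methoxy-6-[(triisopropylsilyl)oxy]phenyl}methyl)-3,5-dihydroxy-4,4-dimethylcyclohexa-2,5-dien-1-one | CCCC(=O)C1=C(O)C(C)(C)C(O)=C(Cc2c(O[Si](C(C)C)(C(C)C)C(C)C)cc(OC)c(C(=O)CCC)c2O)C1=O
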